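Dawn, charged with 0.29 M of reagent against 0.077 M in autumn, ended with less substrate than autumn and with more target. Delta and theta start from the same substrate charge and differ in reagent.

| flask | substrate | reagent | remark | time |
|---|---|---|---|---|
| autumn | 0.31 M | 0.077 M | run made earlier |  |
| dawn | 0.31 M | 0.29 M | run made earlier |  |
| delta | 0.31 M | 0.465 M |  | 3.0 min |
| theta | 0.31 M | 0.150 M |  | 3.0 min |

| run | time / min | target / % | substrate / % |
|---|---|---|---|
| autumn | 0.167 | 0 | 97.0 |
| autumn | 0.500 | 2.6 | 92.9 |
| autumn | 0.833 | 5.2 | 89.4 |
| autumn | 1.33 | 6.9 | 85.6 |
| autumn | 2.00 | 10.0 | 81.3 |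
| autumn | 2.50 | 10.8 | 79.7 |
| autumn | 3.00 | 10.7 | 78.5 |
| dawn | 0.167 | 1.6 | 89.7 |
| dawn | 0.500 | 9.1 | 76.2 |
| dawn | 0.833 | 16.5 | 66.7 |
| dawn | 1.33 | 21.7 | 56.0 |
| dawn | 2.00 | 23.1 | 47.9 |
| dawn | 2.50 | 24.0 | 43.4 |
| dawn | 3.00 | 22.8 | 41.3 |

(readings scatter by 0.5 percentage points)

- the winner by amount of target, in percent of the substrate charged; "neither" if no more than 2 percentage points parts them (delta / theta / neither)
- how much target is there at the end, in percent of the substrate charged: delta
- how much target is there at the end, in percent of the substrate charged: theta

- the earlier runs were read with a standard deviation of 0.5 percentage points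

The last row of each table carries the argument. The e-fold charge c_e is c(reagent) divided by the natural logarithm of charged over remaining substrate, at 3.0 min and 0.31 M of substrate. It replaces the whole falling curve by one mean, a pseudo-first-order picture with reagent held at its charge.

Autumn's row gives 0.318 M and dawn's gives 0.328 M, although their charges differ 3.77-fold. The mean is 0.323 M. The error lies inside the run: at 0.500 min this mean puts dawn at 86.1%, above the reading of 76.2%. So c_e is a reading for the end time.

The target columns add a second reading. Target stands at 49.8% of the lost substrate in autumn and 38.8% in dawn.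

This reckoning leaves 23.7% of the substrate in delta and 62.9% in theta. A straight line through the two shares, stretched beyond dawn for delta, gives 29.9% and 46.0%. Target is then 22.8% in delta and 17.1% in theta, so delta leads.

The forecast also names delta, with 27% in delta, above this reckoning, and 17.5% in theta. Its delta peaks and “then decays to about 27”.

Target stands higher in delta: 24.2%, against 17.9% in theta.

    substrate + intermediate → side product (k = 0.0340 M⁻¹ s⁻¹)
    substrate + reagent ⇌ intermediate (K = 2.40 M⁻¹, k = 0.0400 M⁻¹ s⁻¹)
    reagent + target → over-reaction product (k = 0.0170 M⁻¹ s⁻¹)
    intermediate ⇌ target + by-product (K = 0.310 M, k = 0.0430 s⁻¹)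

Delta keeps 25.9% of its substrate against the 23.7% from c_e. In a neighbour of delta with 0.12 M of reagent, c_e gives 69.0% and the flask holds 68.4%. The gap at the asked time comes from the difference in reagent: theta, with that difference taken away, goes from 17.9% of target to 24.2%. The order of the two turns with time. Left ten times as long, delta's target falls from 24.2% to 2.63%, below theta's 5.94%.

(All runs are calculated from invented constants.)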